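**Retrosynthetic overview**
1. Target 18 comes from CBS reduction of the cross-conjugated dienone 17 (sets C8). The C7=CH2/C8=O pair of ring B comes from methylenation of a C7 ketone followed by SeO2 oxidation of C8, the only allylic CH2.
2. The C3(Me)Cl centre of ring A comes from MeMgBr addition to a C3 ketone, then chloride entry anti to the C2 bromine through a bromonium ion.
3. Key disconnection: ring A by [4+2] of the exo-methylene ketone 7 (C1=C6, activated by C7=O of ring B) with (Z)-1-bromo-2-silyloxybutadiene 10 (C2–C5). This forms C1–C2 and C5–C6 and sets the spiro carbon C6 under a chiral confined acid.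
4. Enabling feature: in ring A the C3(Me)Cl carbon lies para to spiro C6 and next to C2–Br, so ring A is a masked 2-bromo-4-oxocyclohexane. In ring B, C6 is alpha to C7 and flanked by the quaternary C11, so ring B can carry an exo-methylene ketone that cannot isomerise.
5. Ring order: ring B is taken from 2,2-dimethylcyclohexane-1,3-dione (steps 1–5); ring A is closed second (step 8).

Key step: step 8

Remark: all spirocycles are numbered as spiro[5.5]undecanes (ring A = C1–C5, spiro carbon C6, ring B = C7–C11; the C6 descriptor changes from R to S in step 11 by priority only), and it is assumed that a test with both antipodes of the acid in step 8 shows which one gives the (6R) adduct 12.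

**Route**

Step 1
Reactants: 1 2,2-dimethylcyclohexane-1,3-dione
Product: 2 2,2-dimethyl-3-methylidenecyclohexan-1-one
Conditions: Ph3PCH3Br (1.05 equiv), KOt-Bu, THF, 0 °C → rt
Reagents that add atoms: methyltriphenylphosphonium bromide, C[P+](c1ccccc1)(c1ccccc1)c1ccccc1.[Br-]
Why: Wittig methylenation; the two carbonyls are equivalent and one equivalent of ylide should olefinate only one of them, with no stereocentre formed.

Step 2
Reactants: 2 2,2-dimethyl-3-methylidenecyclohexan-1-one
Product: 4 6,6-dimethyl-5-methylidenecyclohex-1-en-1-yl trifluoromethanesulfonate, via lithium enolate 3 (not isolated)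
Conditions: LiN(i-Pr)2, THF, −78 °C; then PhNTf2, −78 → 0 °C
Reagents that add atoms: N-phenylbis(trifluoromethanesulfonimide), O=S(=O)(N(c1ccccc1)S(=O)(=O)C(F)(F)F)C(F)(F)F
Why: enolate O-triflation; the ketone has a single enolisable alpha carbon (the other is quaternary), so the enol triflate can form in one position only.

Step 3
Reactants: 4 6,6-dimethyl-5-methylidenecyclohex-1-en-1-yl trifluoromethanesulfonate
Product: 5 1-bromo-6,6-dimethyl-5-methylidenecyclohex-1-ene
Conditions: LiBr (3 equiv), Ni(OAc)2·4H2O (10 mol %), 1,5-cyclooctadiene (30 mol %), Zn (20 mol %), DMA/THF, rt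
Reagents that add atoms: lithium bromide, [Li+].[Br-]
Why: nickel-catalysed exchange of an enol triflate for an alkenyl bromide (oxidative addition to zerovalent nickel, triflate/bromide exchange, reductive elimination); the neutral conditions avoid cationic rearrangement next to the quaternary carbon.

Step 4
Reactants: 5 1-bromo-6,6-dimethyl-5-methylidenecyclohex-1-ene
Product: 6 rac-4-bromo-5,5-dimethyl-6-methylidenecyclohex-3-en-1-ol
Conditions: SeO2 (0.3 equiv), t-BuOOH (3 equiv), CH2Cl2, rt
Reagents that add atoms: tert-butyl hydroperoxide, CC(C)(C)OO (its oxygen is relayed by selenium dioxide, O=[Se]=O)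
Why: SeO2/t-BuOOH allylic hydroxylation (ene reaction, then [2,3]-sigmatropic shift) should occur at the electron-richer exocyclic alkene, whose only allylic CH2 is the ring carbon that becomes C7; the racemic carbinol centre is removed in step 5.

Step 5
Reactants: 6 rac-4-bromo-5,5-dimethyl-6-methylidenecyclohex-3-en-1-ol
Product: 7 4-bromo-5,5-dimethyl-6-methylidenecyclohex-3-en-1-one
Conditions: Dess–Martin periodinane, CH2Cl2, 0 °C → rt; used at once
Reagents that add atoms: none
Why: Dess–Martin oxidation of the allylic alcohol to the exo-methylene ketone under neutral conditions; the gem-dimethyl carbon leaves no ring hydrogen by which the exocyclic alkene could move into the ring.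

Step 6
Reactants: 8 2-(trimethylsilyloxy)buta-1,3-diene
Product: 9 1-bromobut-3-en-2-one
Conditions: N-bromosuccinimide, THF, −78 °C; used crude
Reagents that add atoms: N-bromosuccinimide, O=C1CCC(=O)N1Br
Why: electrophilic alpha-bromination of a silyl enol ether; only the enol CH2 terminus of the cross-conjugated silyloxydiene is nucleophilic.

Step 7
Reactants: 9 1-bromobut-3-en-2-one
Product: 10 (1Z)-1-bromo-2-(tert-butyldimethylsilyloxy)buta-1,3-diene
Conditions: t-BuMe2SiOTf, i-Pr2NEt, Et2O, −78 → 0 °C
Reagents that add atoms: tert-butyldimethylsilyl trifluoromethanesulfonate, CC(C)(C)[Si](C)(C)OS(=O)(=O)C(F)(F)F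
Why: soft enolisation with O-silylation toward the only alpha C–H (the CH2Br group); the Z enol ether (Br cis to OSi, pointing outward in the s-cis diene) is the expected and the only reactive isomer.

Step 8
Reactants: 7 4-bromo-5,5-dimethyl-6-methylidenecyclohex-3-en-1-one; 10 (1Z)-1-bromo-2-(tert-butyldimethylsilyloxy)buta-1,3-diene (1.5 equiv)
Product: 12 (2S,6R)-2,10-dibromo-11,11-dimethylspiro[5.5]undec-9-ene-3,7-dione, via silyl enol ether cycloadduct 11 (not isolated)
Conditions: chiral confined imidodiphosphorimidate Brønsted acid (IDPi, BINOL-derived, N-triflyl core, 3 mol %), CH2Cl2, −78 → −40 °C; then CF3CO2H, CH2Cl2/H2O, 0 °C → rt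
Reagents that add atoms: none
Why: Proposed new method: the confined chiral acid (as proton or, after silyl transfer from 10, as silylium donor) activates the C7 carbonyl of 7 and the 2-silyloxydiene adds in an asynchronous [4+2] cycloaddition, the bromine-bearing terminus C2 bonding first to the unhindered exocyclic C1 and C5 then closing on C6; the closest known reactions are the imidodiphosphorimidate-catalysed enantioselective spirocyclising Diels–Alder reaction of exo-enones with simple dienes and the acid-catalysed Diels–Alder reaction of 2-silyloxydienes with enones, neither of which has been shown with a 1-bromo-2-silyloxydiene. Ring A is closed in [4+2] mode (in the stepwise limit a 6-endo-trig Michael closure of the C6 silyl enol ether onto the activated vinyl ketone). The quaternary spiro centre C6 is set by the catalyst pocket, which should expose only the Si face of C6 (C7 > C11 > C1) to the diene, so that C5 ends on that face and C1 on the other. C2 forms without control but is equilibrated through the enol during the acidic hydrolysis to the equatorial bromide cis to C11, because an axial bromine would be 1,3-diaxial to the axial C7 arm. The step needs para regioselectivity, secured by the 2-silyloxy group and by the fact that only the unsubstituted diene terminus must attack the carbon that becomes quaternary, and site selectivity, secured because the C9=C10 bromoalkene is not a dienophile and the quaternary C11 stops the exo-methylene from migrating into ring B.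

Step 9
Reactants: 12 (2S,6R)-2,10-dibromo-11,11-dimethylspiro[5.5]undec-9-ene-3,7-dione
Product: 13 (2S,6R)-2,10-dibromo-3-hydroxy-3,11,11-trimethylspiro[5.5]undec-9-en-7-one (C3 epimers)
Conditions: MeMgBr (2.2 equiv), Et2O/CH2Cl2, −78 °C; then H2O
Reagents that add atoms: methylmagnesium bromide, C[Mg]Br
Why: Grignard 1,2-addition should go to the unhindered alpha-bromo ketone C3 and not to C7, which is flanked by the quaternary spiro carbon and is at most enolised; C3 forms as an epimer mixture (mainly methyl anti to bromine, Cornforth model) that need not be controlled because step 10 is convergent.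

Step 10
Reactants: 13 (2S,6R)-2,10-dibromo-3-hydroxy-3,11,11-trimethylspiro[5.5]undec-9-en-7-one (C3 epimers)
Product: 14 (2S,3S,6R)-2,10-dibromo-3-chloro-3,11,11-trimethylspiro[5.5]undec-9-en-7-one
Conditions: HCl (gas), CH2Cl2, −40 → 0 °C
Reagents that add atoms: hydrogen chloride, Cl
Why: SN1 substitution of the tertiary alcohol with neighbouring-group participation: the beta-bromo cation closes to a bromonium ion on the face of the C2 bromine and chloride opens it at tertiary C3 from the opposite face, so C3 is set by C2 and both epimers of 13 should converge on the trans-diequatorial bromochloride.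

Step 11
Reactants: 14 (2S,3S,6R)-2,10-dibromo-3-chloro-3,11,11-trimethylspiro[5.5]undec-9-en-7-one
Product: 15 (2S,3S,6S)-2,10-dibromo-3-chloro-3,11,11-trimethyl-7-methylidenespiro[5.5]undec-9-ene
Conditions: Cp2Ti(μ-Cl)(μ-CH2)AlMe2 (Tebbe reagent), pyridine, THF/toluene, −40 °C → rt
Reagents that add atoms: Tebbe reagent Cp2Ti(μ-Cl)(μ-CH2)AlMe2, C[Al-]1(C)C[Ti](C2C=CC=C2)(C2C=CC=C2)[Cl+]1
Why: Tebbe methylenation ([2+2] of Cp2Ti=CH2 with the carbonyl, then cycloreversion) is non-basic, so it suits a hindered ketone with acidic C8 hydrogens and leaves the diequatorial halides (no anti-periplanar hydrogen for E2) untouched.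

Step 12
Reactants: 15 (2S,3S,6S)-2,10-dibromo-3-chloro-3,11,11-trimethyl-7-methylidenespiro[5.5]undec-9-ene
Product: 16 (2S,3S,6S)-2,10-dibromo-3-chloro-3,11,11-trimethyl-7-methylidenespiro[5.5]undec-9-en-8-ol (C8 epimers)
Conditions: SeO2 (0.3 equiv), t-BuOOH (3 equiv), CH2Cl2, rt
Reagents that add atoms: tert-butyl hydroperoxide, CC(C)(C)OO (its oxygen is relayed by selenium dioxide, O=[Se]=O)
Why: SeO2 allylic hydroxylation (ene reaction at C7=CH2, then [2,3]-shift back) can only reach C8, the one allylic CH2 of the molecule (C6 and C11 are quaternary, ring A has no alkene); the C8 configuration is not controlled here and is reset in steps 13 and 14.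

Step 13
Reactants: 16 (2S,3S,6S)-2,10-dibromo-3-chloro-3,11,11-trimethyl-7-methylidenespiro[5.5]undec-9-en-8-ol (C8 epimers)
Product: 17 (2S,3S,6S)-2,10-dibromo-3-chloro-3,11,11-trimethyl-7-methylidenespiro[5.5]undec-9-en-8-one
Conditions: Dess–Martin periodinane, CH2Cl2, 0 °C → rt
Reagents that add atoms: none
Why: Dess–Martin oxidation of the doubly allylic alcohol converges both C8 epimers on one cross-conjugated dienone under neutral conditions.

Step 14
Reactants: 17 (2S,3S,6S)-2,10-dibromo-3-chloro-3,11,11-trimethyl-7-methylidenespiro[5.5]undec-9-en-8-one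
Product: 18 (2S,3S,6S,8R)-2,10-dibromo-3-chloro-3,11,11-trimethyl-7-methylidenespiro[5.5]undec-9-en-8-ol (target)
Conditions: (S)-2-methyl-CBS-oxazaborolidine (20 mol %), catecholborane, toluene, −78 °C; then pH 7 buffer
Reagents that add atoms: none
Why: Corey–Bakshi–Shibata reduction; the C7 flank (fully substituted, its exo-methylene eclipsing the carbonyl, quaternary C6 behind) should act as the large group and C9–H as the small one, so the (S)-catalyst delivers hydride to give (8R) by reagent control, and the 1,2-mode spares the beta-bromo enone and the alkyl halides.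

**Compound list**
1 | 2,2-dimethylcyclohexane-1,3-dione | CC1(C)C(=O)CCCC1=O | starting material
2 | 2,2-dimethyl-3-methylidenecyclohexan-1-one | C=C1CCCC(=O)C1(C)C | intermediate
3 | lithium 6,6-dimethyl-5-methylidenecyclohex-1-en-1-olate (lithium enolate of 2) | C=C1CCC=C(O[Li])C1(C)C | intermediate (not isolated)
4 | 6,6-dimethyl-5-methylidenecyclohex-1-en-1-yl trifluoromethanesulfonate | C=C1CCC=C(OS(=O)(=O)C(F)(F)F)C1(C)C | intermediate
5 | 1-bromo-6,6-dimethyl-5-methylidenecyclohex-1-ene | C=C1CCC=C(Br)C1(C)C | intermediate
6 | rac-4-bromo-5,5-dimethyl-6-methylidenecyclohex-3-en-1-ol | C=C1C(O)CC=C(Br)C1(C)C | intermediate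
7 | 4-bromo-5,5-dimethyl-6-methylidenecyclohex-3-en-1-one | C=C1C(=O)CC=C(Br)C1(C)C | intermediate
8 | 2-(trimethylsilyloxy)buta-1,3-diene | C=CC(=C)O[Si](C)(C)C | starting material
9 | 1-bromobut-3-en-2-one | C=CC(=O)CBr | intermediate
10 | (1Z)-1-bromo-2-(tert-butyldimethylsilyloxy)buta-1,3-diene | Br/C=C(/C=C)O[Si](C)(C)C(C)(C)C | intermediate
11 | (6R)-2,10-dibromo-3-(tert-butyldimethylsilyloxy)-11,11-dimethylspiro[5.5]undeca-3,9-dien-7-one (C2 epimers) | O=C1CC=C(Br)C(C)(C)[C@]12CC=C(O[Si](C)(C)C(C)(C)C)C(Br)C2 | intermediate (not isolated)
12 | (2S,6R)-2,10-dibromo-11,11-dimethylspiro[5.5]undec-9-ene-3,7-dione | O=C1CC=C(Br)C(C)(C)[C@]12CCC(=O)[C@@H](Br)C2 | intermediate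
13 | (2S,6R)-2,10-dibromo-3-hydroxy-3,11,11-trimethylspiro[5.5]undec-9-en-7-one (C3 epimers) | O=C1CC=C(Br)C(C)(C)[C@]12CCC(C)(O)[C@@H](Br)C2 | intermediate
14 | (2S,3S,6R)-2,10-dibromo-3-chloro-3,11,11-trimethylspiro[5.5]undec-9-en-7-one | O=C1CC=C(Br)C(C)(C)[C@]12CC[C@](C)(Cl)[C@@H](Br)C2 | intermediate
15 | (2S,3S,6S)-2,10-dibromo-3-chloro-3,11,11-trimethyl-7-methylidenespiro[5.5]undec-9-ene | C=C1CC=C(Br)C(C)(C)[C@]12CC[C@](C)(Cl)[C@@H](Br)C2 | intermediate
16 | (2S,3S,6S)-2,10-dibromo-3-chloro-3,11,11-trimethyl-7-methylidenespiro[5.5]undec-9-en-8-ol (C8 epimers) | C=C1C(O)C=C(Br)C(C)(C)[C@]12CC[C@](C)(Cl)[C@@H](Br)C2 | intermediate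
17 | (2S,3S,6S)-2,10-dibromo-3-chloro-3,11,11-trimethyl-7-methylidenespiro[5.5]undec-9-en-8-one | C=C1C(=O)C=C(Br)C(C)(C)[C@]12CC[C@](C)(Cl)[C@@H](Br)C2 | intermediate
18 | (2S,3S,6S,8R)-2,10-dibromo-3-chloro-3,11,11-trimethyl-7-methylidenespiro[5.5]undec-9-en-8-ol | C=C1[C@H](O)C=C(Br)C(C)(C)[C@]12CC[C@](C)(Cl)[C@@H](Br)C2 | target

**Step count**
Total steps: 14. Longest linear sequence: 12 (steps 1–5 and 8–14); the diene branch is steps 6–7.

**Steps most likely to fail**

Step 8 (proposed new method). The strong acid may protodesilylate diene 10 or ionise the allylic C2–Br bond of the adduct. The reaction may stop after the first C–C bond (open-chain Mukaiyama–Michael product), or enone 7 may react as an oxadiene with the enol ether bond. Enantiofacial control at C6 may also be poor. The fallback uses known chemistry and sets out from 7. A thermal Diels–Alder reaction with commercial 2-(trimethylsilyloxy)buta-1,3-diene 8 (toluene, 80 °C) should give the racemic trimethylsilyl enol ether cycloadduct F1. Hydrolysis (aq. HCl, THF) should give the spiro-diketone F2, which is achiral because ring A is symmetric until C2 is substituted. C6 and C2 would then be set together by an enamine-catalysed alpha-bromination that selects one of the two enantiotopic arms (C2-symmetric 4,5-diphenylimidazolidine, benzoic acid, 4,4-dibromo-2,6-di-tert-butylcyclohexa-2,5-dienone, THF, −30 °C; the hindered C7 ketone cannot form an enamine). Equilibration of C2 as in step 8 brings the route back at 12.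

Step 10. The open tertiary cation may be captured by chloride before bromine bridges, giving the cis dihalide. E1 elimination may compete, and reversible ionisation may let C3 drift to the more stable epimer with axial chlorine. The fallback sets out from 13. Reductive elimination of the bromohydrin (Zn, AcOH, Et2O) should give the C2=C3 alkene, (6R)-10-bromo-3,11,11-trimethylspiro[5.5]undeca-2,9-dien-7-one F3. Anti bromochlorination with n-Bu4N[BrCl2] (CH2Cl2, −78 °C) follows. The bromonium ion should form on the face away from the axial C7 arm and chloride should open it at tertiary C3, which brings the route back at 14.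

Step 14. Both flanks of the C8 ketone are alkenyl, so facial discrimination by the catalyst may be weak, and hydroboration or 1,4-reduction of the exo-methylene enone may compete. The fallback sets out from 17. Luche reduction (NaBH4, CeCl3·7H2O, MeOH, −78 °C) should give the epimer mixture 16. Lipase-catalysed acylation (Burkholderia cepacia lipase, vinyl acetate, t-BuOMe) should, by the Kazlauskas rule, acylate the (8R) epimer to the (8R)-acetate F4 and leave the (8S)-alcohol F5. F5 is separated, reoxidised to 17 with Dess–Martin periodinane and recycled. Methanolysis of F4 (K2CO3, MeOH, 0 °C) brings the route back at 18.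

Further compounds
F1 | step 8 | rac-10-bromo-11,11-dimethyl-3-(trimethylsilyloxy)spiro[5.5]undeca-3,9-dien-7-one | O=C1CC=C(Br)C(C)(C)C12CC=C(O[Si](C)(C)C)CC2
F2 | step 8 | 10-bromo-11,11-dimethylspiro[5.5]undec-9-ene-3,7-dione | O=C1CC=C(Br)C(C)(C)C12CCC(=O)CC2
F3 | step 10 | (6R)-10-bromo-3,11,11-trimethylspiro[5.5]undeca-2,9-dien-7-one | O=C1CC=C(Br)C(C)(C)[C@]12CCC(C)=CC2
F4 | step 14 | (2S,3S,6S,8R)-2,10-dibromo-3-chloro-3,11,11-trimethyl-7-methylidenespiro[5.5]undec-9-en-8-yl acetate | C=C1[C@H](OC(C)=O)C=C(Br)C(C)(C)[C@]12CC[C@](C)(Cl)[C@@H](Br)C2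
F5 | step 14 | (2S,3S,6S,8S)-2,10-dibromo-3-chloro-3,11,11-trimethyl-7-methylidenespiro[5.5]undec-9-en-8-ol | C=C1[C@@H](O)C=C(Br)C(C)(C)[C@]12CC[C@](C)(Cl)[C@@H](Br)C2
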